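## The problem

The target (21) is a single cyclohexane ring. In quinate numbering C1 is quaternary (OH, CO2H), C2 and C6 are methylene, and C3, C4 and C5 are secondary carbinol carbons. O3 is cis to O4, O5 is trans to O4, and O1 lies on the face of O3 and O4. The contiguous triad C3–C4–C5 can be built by relay (C5 directs C4, C4 directs C3). C1 is insulated from it by a CH2 group on each side, so it must be set by 1,3-induction from C5 or by an external reagent. The three secondary oxygens must emerge in three different states: O4 and O5 carry the (E)-4-hydroxycinnamoyl groups and the axial 3-OH stays free. The cis O3/O4 pair is where an ester migrates under base. The cinnamate esters tolerate neither ozone, single-electron reductants, hydrogenation nor hydroxide, and free phenols do not tolerate quinone oxidants. The esters must therefore go on after all redox chemistry on the ring, with masked phenols, and every later unmasking (including release of the tertiary α-hydroxy acid) must be non-basic. The enabling feature is the C3–C4 bond: two adjacent ring carbinol carbons with cis oxygens, each at the aldehyde oxidation level once the bond is removed. Ring and both stereocentres can then come from reductive coupling of a 3,4-seco 1,6-dialdehyde.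

## Retrosynthesis

**Protecting groups (21 ⇐ 20 ⇐ 19).** Only protecting-group bonds are cut: the tert-butyl ester, then the two aryl silyl ethers and the tertiary silyl ether. Acid for the ester and buffered fluoride for silicon are chosen over saponification or hydrogenolysis, which the cinnamates would not survive. Precursor 19 is the fully masked target; the forward steps must not move an acyl group from O4 to O3.

**Ester C–O bonds (19 ⇐ 18 + 15; 18 ⇐ 17; 17 ⇐ 11 + 15).** The two ester bonds are cut one at a time. A one-pot diacylation of a 3,4,5-triol would rely on the axial 3-OH being inert, which quinate chemistry does not guarantee. In diol 11 the O5 position is already tagged as a 4-methoxybenzyl ether, so only equatorial O4 has to be told from axial O3. This is asked of a tin acetal in the forward direction. Oxidative removal of the benzyl-type ether then exposes O5 alone. The acyl donor 15 carries a silyl-capped phenol.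

**C3–C4 (11 ⇐ 10).** This is the central cut. Cutting C1–C2 or C1–C6 (aldol logic) would leave the quaternary centre to be made during ring closure. Cutting C4–C5 or C5–C6 would leave a β-hydroxy carbonyl prone to dehydration. Cutting C3–C4 removes the ring and two stereocentres at once and leaves an acyclic chain (10) with only the 1,3-related centres C1 and C5. The forward reaction must give the 3,4-cis, 4,5-trans diol and leave the ester, the ethers and the α-alkoxy group untouched.

**Aldehydes from alkenes (10 ⇐ 9).** Both formyl carbons are cut back to terminal alkenes, a vinyl group on C5 and an allyl group on C1. The sensitive dialdehyde then exists only for one step, and the two chain ends come from robust, cheap alkene units. The forward cleavage must spare the electron-rich benzyl ether.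

**C1–C2 (9 ⇐ 8 ⇐ 6 + 7).** The allyl group is cut from the tertiary carbinol, giving α-keto ester 6 and allylstannane 7. The alternative cut at C1–C6 would require alkylating a tetrasubstituted enolate with a β-alkoxy electrophile and offers no stereocontrol. Addition to the ketone can use the C5 ether in a six-membered chelate. The forward step must deliver the 1,3-anti relation of O1 and O5.

**C1–C6 and C1–CO2 (6 ⇐ 5 ⇐ 4 ⇐ 3 ⇐ 1 + 2).** C1 is treated as a doubly nucleophilic acyl carbon, 1,3-dithiane 1. It first opens (S)-2-vinyloxirane 2 at the CH2 terminus, which installs C6, C5 with its oxygen, and the future C4. After etherification it is C-carboxylated to the tert-butyl ester. The only stereocentre bought is that of 2; everything else descends from it.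

**Acyl donor (15 ⇐ 14 ⇐ 12).** The acid chloride is cut back to p-coumaric acid 12 through the silyl-protected acid 14.

## Roads not taken

**Alternative 1:** The ring is cut at C1–C2 at the 3-keto oxidation level. Forward, 3-dehydroquinate synthase (NAD+ and Co2+, divalent cobalt, as cofactors) converts 3-deoxy-D-arabino-heptulosonic acid 7-phosphate A1 into 3-dehydroquinic acid A2. Oxidation, phosphate loss, reduction and aldol closure all occur in one active site. Reduction of the C3 ketone would lead to (−)-quinic acid A3.
- Merits: one aqueous step closes the ring with complete control of C1, C4 and C5 and no protecting groups. In ring construction and stereocontrol this is plainly better than the pinacol route, which needs eight steps and two substrate-controlled selectivities.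
- Weak points: A1 is itself a multistep or second-enzyme preparation. A2 is a β-hydroxy ketone that dehydrates readily, and its ketone must be reduced to the axial alcohol. The product is an unprotected tetrol acid, so the O3/O4/O5 differentiation still lies ahead.
- Comparison: the chosen plan is purely chemical and needs no protein production. It delivers diol 11 with O5 and O1 already capped, so acylation can start at once.

**Alternative 2:** The cut is C5–C6. Forward, the methyl ketone of (4R,5R)-2,2-dimethyl-5-(2-oxopropyl)-1,3-dioxolane-4-carbaldehyde A6 enolises at the methyl group and adds to the aldehyde. This gives (3R,4S,5R)-5-hydroxy-3,4-O-isopropylidene-3,4-dihydroxycyclohexanone A7.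
- Merits: C3 and C4 come from the chiral pool and the aldol is operationally simple. Two purchased stereocentres are more than the one the chosen plan buys.
- Weak points:
  - Enolisation toward C2 would expel the C3 acetal oxygen, and the β-hydroxy ketone A7 can dehydrate or revert.
  - The C5 configuration rests on the aldol alone.
  - C1 still needs a carboxyl carbon added to the ketone with the hydroxyl axial, which costs further steps and a second selectivity problem.
  - The acetonide ties O3 to O4, whereas the target needs O4 paired with O5, so a protecting-group exchange follows.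
  - With the atom mapping this cut imposes (sugar C2–C5 become ring C2–C5), the natural 3R centre corresponds to 2-deoxy-L-ribose A5. The abundant 2-deoxy-D-ribose A4 would lead to the mirror-image series.
- Comparison: in the chosen plan the carboxyl is present from step 3 and the oxygen pattern of 11 already matches the target.

**Alternative 3:** No ring bond is cut; both Cα=Cβ bonds of the side chains are. Forward, allyl 3-O-(tert-butyldimethylsilyl)-4,5-bis-O-(carboxyacetyl)quinate A8 condenses twice with 4-hydroxybenzaldehyde A9 (piperidine, pyridine, loss of two CO2). This gives the 3-O-(tert-butyldimethylsilyl) derivative of the target's allyl ester, A10.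
- Merits: the ring and all four stereocentres are bought as quinic acid A3. The phenols need no protection, the E geometry is assured, and the route is far shorter. In step count and stereochemical certainty it is the better road, and it avoids the phenol silylation and desilylation that the chosen plan needs.
- Weak points: selective 3-O-silylation and 4,5-bis-malonylation of a quinate must be achieved first. Malonic half-esters can decarboxylate to acetates if condensation lags. The warm amine medium invites acyl migration.
- Comparison: the chosen plan can only set its independence from the natural skeleton against this. Either enantiomer is available from the antipode of 2, isotope labels can be placed at any ring carbon, and C2/C6 analogues are accessible. The differentiated oxygens of 11 also need no selective protection of a polyol.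

Key step: step 8

Assumption: (S)-2-vinyloxirane 2 is bought as the single enantiomer (it is the epoxide left by hydrolytic kinetic resolution of racemic butadiene monoepoxide).
Remark: ring positions use quinic acid numbering (C1 bears the carboxyl; O3 and O4 cis; O5 trans to O4 and cis to the carboxyl); "quinate" means an ester of (−)-quinic acid with this configuration.

## Route

Step 1
Reactants: 1 1,3-dithiane; 2 (S)-2-vinyloxirane
Product: 3 (2R)-1-(1,3-dithian-2-yl)but-3-en-2-ol
Conditions: n-BuLi, THF, −30 °C, 2 h; then 2, −78 → 0 °C; then H2O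
Reagents that add atoms: none
Why: Corey–Seebach dithiane anion opens the epoxide by SN2 attack at the unsubstituted CH2; the C–O bond at the stereocentre is untouched (the descriptor changes from S to R by priority only), and the unhindered 2-lithiodithiane should prefer direct over allylic (SN2′) opening.

Step 2
Reactants: 3 (2R)-1-(1,3-dithian-2-yl)but-3-en-2-ol
Product: 4 2-{(2R)-2-[(4-methoxybenzyl)oxy]but-3-en-1-yl}-1,3-dithiane
Conditions: NaH, 4-methoxybenzyl chloride, Bu4NI (cat.), DMF, 0 °C → rt
Reagents that add atoms: 4-methoxybenzyl chloride, COc1ccc(CCl)cc1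
Why: Williamson etherification of the secondary alkoxide; NaH does not deprotonate the dithiane C–H, and a benzyl-type ether (unlike a silyl ether) cannot undergo 1,4-silyl migration in the next step.

Step 3
Reactants: 4 2-{(2R)-2-[(4-methoxybenzyl)oxy]but-3-en-1-yl}-1,3-dithiane
Product: 5 tert-butyl 2-{(2R)-2-[(4-methoxybenzyl)oxy]but-3-en-1-yl}-1,3-dithiane-2-carboxylate
Conditions: t-BuLi, THF/HMPA (10:1), −78 °C, 10 min; then Boc2O, −78 → 0 °C; then H2O
Reagents that add atoms: di-tert-butyl dicarbonate, CC(C)(C)OC(=O)OC(=O)OC(C)(C)C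
Why: Second Corey–Seebach metalation followed by C-acylation; the dithiane C–H is the most acidic site, and a short metalation at −78 °C should suppress benzylic deprotonation and Wittig rearrangement of the allylic ether; the product has no α-hydrogen and cannot react further.

Step 4
Reactants: 5 tert-butyl 2-{(2R)-2-[(4-methoxybenzyl)oxy]but-3-en-1-yl}-1,3-dithiane-2-carboxylate
Product: 6 tert-butyl (4R)-4-[(4-methoxybenzyl)oxy]-2-oxohex-5-enoate
Conditions: PhI(OCOCF3)2, MeCN/H2O (9:1), 0 °C, 15 min; then aq. NaHCO3; used crude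
Reagents that add atoms: water, O
Why: Oxidative dithioacetal hydrolysis; the thiophilic iodine reagent should attack sulfur much faster than the terminal alkene or the anisyl ring, and the cold, brief, base-free conditions are chosen to avoid E1cB loss of the β-alkoxy group from the keto ester.

Step 5
Reactants: 6 tert-butyl (4R)-4-[(4-methoxybenzyl)oxy]-2-oxohex-5-enoate; 7 allyltributylstannane
Product: 8 tert-butyl (2S,4R)-2-hydroxy-4-[(4-methoxybenzyl)oxy]-2-(prop-2-en-1-yl)hex-5-enoate
Conditions: MgBr2·OEt2 (2.5 equiv), CH2Cl2, −78 °C, 15 min; then 7, −78 → −20 °C; aq. NaHCO3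
Reagents that add atoms: none
Why: Chelation-controlled Lewis-acid allylation of an activated ketone; MgBr2 should bind the ketone oxygen and the β-ether oxygen in a six-membered chelate with the vinyl group pseudo-equatorial, and the allyl group enters on the face away from it, which gives the 1,3-anti O1/O5 relation (2S) that becomes trans on the ring.

Step 6
Reactants: 8 tert-butyl (2S,4R)-2-hydroxy-4-[(4-methoxybenzyl)oxy]-2-(prop-2-en-1-yl)hex-5-enoate
Product: 9 tert-butyl (2S,4R)-4-[(4-methoxybenzyl)oxy]-2-(prop-2-en-1-yl)-2-[(triethylsilyl)oxy]hex-5-enoate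
Conditions: Et3SiOTf, 2,6-lutidine, CH2Cl2, −78 → 0 °C
Reagents that add atoms: triethylsilyl trifluoromethanesulfonate, CC[Si](CC)(CC)OS(=O)(=O)C(F)(F)F
Why: Silylation of a hindered tertiary α-hydroxy ester needs the silyl triflate; the low temperature spares the tert-butyl ester and the benzyl ether, and the cap prevents lactol formation between O1 and the C4 aldehyde later.

Step 7
Reactants: 9 tert-butyl (2S,4R)-4-[(4-methoxybenzyl)oxy]-2-(prop-2-en-1-yl)-2-[(triethylsilyl)oxy]hex-5-enoate
Product: 10 tert-butyl (2R,4R)-4-[(4-methoxybenzyl)oxy]-5-oxo-2-(2-oxoethyl)-2-[(triethylsilyl)oxy]pentanoate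
Conditions: O3, CH2Cl2, −78 °C (stopped at first blue tint); then PPh3, −78 °C → rt; used crude
Reagents that add atoms: ozone, [O-][O+]=O
Why: Criegee ozonolysis of both monosubstituted alkenes, which react faster than the anisyl ring at −78 °C; neutral phosphine reduction and immediate use should avoid epimerisation at the α-alkoxy aldehyde carbon (C5) and β-elimination of the silyloxy group (descriptors change to 2R by priority only).

Step 8
Reactants: 10 tert-butyl (2R,4R)-4-[(4-methoxybenzyl)oxy]-5-oxo-2-(2-oxoethyl)-2-[(triethylsilyl)oxy]pentanoate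
Product: 11 tert-butyl (1S,3R,4R,5R)-3,4-dihydroxy-5-[(4-methoxybenzyl)oxy]-1-[(triethylsilyl)oxy]cyclohexane-1-carboxylate
Conditions: SmI2 (2.5 equiv, 0.1 M in THF), t-BuOH (3 equiv), THF, −78 °C → rt, slow addition of 10 (final 0.01 M); aq. NaHCO3
Reagents that add atoms: none
Why: Samarium diiodide (divalent samarium) transfers one electron to each aldehyde, and the resulting ketyls, held on trivalent samarium, join at carbon to form the C3–C4 bond; protonation gives the diol. The closest known reaction type is the SmI2 pinacol cyclisation of sugar-derived 1,6-dialdehydes to cis-cyclohexane-1,2-diols (cyclitol synthesis). The six-membered carbocycle closes by 6-exo-trig attack of one ketyl carbon on the other carbonyl (or by diketyl recombination) through a chair in which the C5 ether and the ester are equatorial. C4 is controlled by C5: the samarium-bound oxygen avoids the adjacent C–O dipole and bulk, so O4 ends trans to O5. C3 is controlled by the metal bridge: one trivalent samarium spans both oxygens, which keeps them cis and places O3 axial. That axial O3 is syn to the axial silyloxy group at C1, the same arrangement natural quinates adopt, and the long O–Si bond keeps the penalty small. The step needs the 3,4-cis/4,5-trans isomer out of four and must leave the rest intact: aldehydes are reduced far faster than the tert-butyl ester, and at −78 °C without HMPA the α-alkoxy group is expected to couple rather than be expelled. High dilution disfavours intermolecular coupling.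

Step 9
Reactants: 12 p-coumaric acid
Product: 14 (2E)-3-{4-[(tert-butyldimethylsilyl)oxy]phenyl}prop-2-enoic acid, via silyl ester 13 (not isolated)
Conditions: t-BuMe2SiCl (2.4 equiv), imidazole, DMF, rt; then K2CO3 (cat.), THF/MeOH/H2O, 0 °C; pH 4 work-up
Reagents that add atoms: tert-butyldimethylsilyl chloride, CC(C)(C)[Si](C)(C)Cl
Why: Both acidic OH groups are silylated; the silyl ester is far more labile than the aryl silyl ether and is hydrolysed selectively.

Step 10
Reactants: 14 (2E)-3-{4-[(tert-butyldimethylsilyl)oxy]phenyl}prop-2-enoic acid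
Product: 15 (2E)-3-{4-[(tert-butyldimethylsilyl)oxy]phenyl}prop-2-enoyl chloride
Conditions: (COCl)2, DMF (cat.), CH2Cl2, 0 °C → rt; evaporated, used crude in steps 11 and 13
Reagents that add atoms: oxalyl chloride, ClC(=O)C(=O)Cl
Why: Vilsmeier-catalysed acid chloride formation; the aryl silyl ether tolerates anhydrous HCl for the short reaction time and the E alkene is not affected.

Step 11
Reactants: 11 tert-butyl (1S,3R,4R,5R)-3,4-dihydroxy-5-[(4-methoxybenzyl)oxy]-1-[(triethylsilyl)oxy]cyclohexane-1-carboxylate; 15 (2E)-3-{4-[(tert-butyldimethylsilyl)oxy]phenyl}prop-2-enoyl chloride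
Product: 17 tert-butyl 4-O-[(2E)-3-{4-[(tert-butyldimethylsilyl)oxy]phenyl}prop-2-enoyl]-5-O-(4-methoxybenzyl)-1-O-(triethylsilyl)quinate, via stannylene acetal 16 (not isolated)
Conditions: Bu2SnO, toluene, reflux (water removed), 3 h; then 15 (1.05 equiv), toluene, 0 °C → rt
Reagents that add atoms: none
Why: Tin-acetal-directed monoacylation of a cis-1,2-diol; in the five-membered stannylene the equatorial oxygen is the more nucleophilic, so O4 is acylated, and the axial O3 is further shielded by the syn-axial silyloxy group; no base is present, which limits acyl migration.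

Step 12
Reactants: 17 tert-butyl 4-O-[(2E)-3-{4-[(tert-butyldimethylsilyl)oxy]phenyl}prop-2-enoyl]-5-O-(4-methoxybenzyl)-1-O-(triethylsilyl)quinate
Product: 18 tert-butyl 4-O-[(2E)-3-{4-[(tert-butyldimethylsilyl)oxy]phenyl}prop-2-enoyl]-1-O-(triethylsilyl)quinate
Conditions: DDQ (1.5 equiv), CH2Cl2/pH 7 buffer (10:1), 0 °C → rt
Reagents that add atoms: none
Why: Oxidative cleavage of the 4-methoxybenzyl ether by benzylic hydride abstraction; the silyl-capped phenol and the electron-poor cinnamate are not oxidised, and the buffer protects the silyl ether and the tert-butyl ester.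

Step 13
Reactants: 18 tert-butyl 4-O-[(2E)-3-{4-[(tert-butyldimethylsilyl)oxy]phenyl}prop-2-enoyl]-1-O-(triethylsilyl)quinate; 15 (2E)-3-{4-[(tert-butyldimethylsilyl)oxy]phenyl}prop-2-enoyl chloride
Product: 19 tert-butyl 4,5-bis-O-[(2E)-3-{4-[(tert-butyldimethylsilyl)oxy]phenyl}prop-2-enoyl]-1-O-(triethylsilyl)quinate
Conditions: 15 (1.1 equiv), pyridine, DMAP (0.1 equiv), CH2Cl2, −20 → 0 °C
Reagents that add atoms: none
Why: Acylation of the equatorial secondary 5-OH with an acid chloride; the axial 3-OH, flanked by the syn-axial silyloxy group, should react more slowly, and low temperature with near-stoichiometric reagent keeps it free.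

Step 14
Reactants: 19 tert-butyl 4,5-bis-O-[(2E)-3-{4-[(tert-butyldimethylsilyl)oxy]phenyl}prop-2-enoyl]-1-O-(triethylsilyl)quinate
Product: 20 tert-butyl ester of the target
Conditions: Bu4NF (3.5 equiv), AcOH (3.5 equiv), THF, 0 °C → rt
Reagents that add atoms: none
Why: Fluoride desilylation buffered with acetic acid; the aryl silyl ethers go first, the tertiary triethylsilyl ether follows, and the buffer keeps the medium from promoting 4→3 acyl migration or ester cleavage (any silyl ether left at O1 would fall in step 15).

Step 15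
Reactants: 20 tert-butyl ester of the target
Product: 21 (1S,3R,4R,5R)-1,3-dihydroxy-4,5-bis{[(2E)-3-(4-hydroxyphenyl)prop-2-enoyl]oxy}cyclohexane-1-carboxylic acid
Conditions: CF3CO2H/CH2Cl2 (1:1), H2O (2 equiv), 0 °C → rt; evaporation, reversed-phase chromatography
Reagents that add atoms: none
Why: Acidolysis of the tert-butyl ester by the E1 pathway; cinnamate esters are stable to the acid, and without base no acyl migration to the cis 3-OH is expected; no stereocentre is touched.

## Compound list

1 | 1,3-dithiane | C1CSCSC1 | starting material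
2 | (S)-2-vinyloxirane | C=C[C@H]1CO1 | starting material
3 | (2R)-1-(1,3-dithian-2-yl)but-3-en-2-ol | C=C[C@H](O)CC1SCCCS1 | intermediate
4 | 2-{(2R)-2-[(4-methoxybenzyl)oxy]but-3-en-1-yl}-1,3-dithiane | C=C[C@H](OCc1ccc(OC)cc1)CC1SCCCS1 | intermediate
5 | tert-butyl 2-{(2R)-2-[(4-methoxybenzyl)oxy]but-3-en-1-yl}-1,3-dithiane-2-carboxylate | C=C[C@H](OCc1ccc(OC)cc1)CC1(C(=O)OC(C)(C)C)SCCCS1 | intermediate
6 | tert-butyl (4R)-4-[(4-methoxybenzyl)oxy]-2-oxohex-5-enoate | C=C[C@H](OCc1ccc(OC)cc1)CC(=O)C(=O)OC(C)(C)C | intermediate
7 | allyltributylstannane | C=CC[Sn](CCCC)(CCCC)CCCC | starting material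
8 | tert-butyl (2S,4R)-2-hydroxy-4-[(4-methoxybenzyl)oxy]-2-(prop-2-en-1-yl)hex-5-enoate | C=C[C@H](OCc1ccc(OC)cc1)C[C@](O)(C(=O)OC(C)(C)C)CC=C | intermediate
9 | tert-butyl (2S,4R)-4-[(4-methoxybenzyl)oxy]-2-(prop-2-en-1-yl)-2-[(triethylsilyl)oxy]hex-5-enoate | C=C[C@H](OCc1ccc(OC)cc1)C[C@](O[Si](CC)(CC)CC)(C(=O)OC(C)(C)C)CC=C | intermediate
10 | tert-butyl (2R,4R)-4-[(4-methoxybenzyl)oxy]-5-oxo-2-(2-oxoethyl)-2-[(triethylsilyl)oxy]pentanoate | O=C[C@H](OCc1ccc(OC)cc1)C[C@](O[Si](CC)(CC)CC)(C(=O)OC(C)(C)C)CC=O | intermediate
11 | tert-butyl (1S,3R,4R,5R)-3,4-dihydroxy-5-[(4-methoxybenzyl)oxy]-1-[(triethylsilyl)oxy]cyclohexane-1-carboxylate (tert-butyl 5-O-(4-methoxybenzyl)-1-O-(triethylsilyl)quinate) | O[C@@H]1[C@H](O)C[C@@](O[Si](CC)(CC)CC)(C(=O)OC(C)(C)C)C[C@H]1OCc1ccc(OC)cc1 | intermediate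
12 | p-coumaric acid, (2E)-3-(4-hydroxyphenyl)prop-2-enoic acid | OC(=O)/C=C/c1ccc(O)cc1 | starting material
13 | tert-butyldimethylsilyl (2E)-3-{4-[(tert-butyldimethylsilyl)oxy]phenyl}prop-2-enoate | CC(C)(C)[Si](C)(C)OC(=O)/C=C/c1ccc(O[Si](C)(C)C(C)(C)C)cc1 | intermediate
14 | (2E)-3-{4-[(tert-butyldimethylsilyl)oxy]phenyl}prop-2-enoic acid | OC(=O)/C=C/c1ccc(O[Si](C)(C)C(C)(C)C)cc1 | intermediate
15 | (2E)-3-{4-[(tert-butyldimethylsilyl)oxy]phenyl}prop-2-enoyl chloride | ClC(=O)/C=C/c1ccc(O[Si](C)(C)C(C)(C)C)cc1 | intermediate
16 | 3,4-O-(dibutylstannylene) acetal of 11 | CCCC[Sn]1(CCCC)O[C@@H]2[C@H](O1)C[C@@](O[Si](CC)(CC)CC)(C(=O)OC(C)(C)C)C[C@H]2OCc1ccc(OC)cc1 | intermediate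
17 | tert-butyl 4-O-[(2E)-3-{4-[(tert-butyldimethylsilyl)oxy]phenyl}prop-2-enoyl]-5-O-(4-methoxybenzyl)-1-O-(triethylsilyl)quinate | O=C(/C=C/c1ccc(O[Si](C)(C)C(C)(C)C)cc1)O[C@@H]1[C@H](O)C[C@@](O[Si](CC)(CC)CC)(C(=O)OC(C)(C)C)C[C@H]1OCc1ccc(OC)cc1 | intermediate
18 | tert-butyl 4-O-[(2E)-3-{4-[(tert-butyldimethylsilyl)oxy]phenyl}prop-2-enoyl]-1-O-(triethylsilyl)quinate | O=C(/C=C/c1ccc(O[Si](C)(C)C(C)(C)C)cc1)O[C@@H]1[C@H](O)C[C@@](O[Si](CC)(CC)CC)(C(=O)OC(C)(C)C)C[C@H]1O | intermediate
19 | tert-butyl 4,5-bis-O-[(2E)-3-{4-[(tert-butyldimethylsilyl)oxy]phenyl}prop-2-enoyl]-1-O-(triethylsilyl)quinate | O=C(/C=C/c1ccc(O[Si](C)(C)C(C)(C)C)cc1)O[C@@H]1[C@H](O)C[C@@](O[Si](CC)(CC)CC)(C(=O)OC(C)(C)C)C[C@H]1OC(=O)/C=C/c1ccc(O[Si](C)(C)C(C)(C)C)cc1 | intermediate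
20 | tert-butyl ester of the target | O=C(/C=C/c1ccc(O)cc1)O[C@@H]1[C@H](O)C[C@@](O)(C(=O)OC(C)(C)C)C[C@H]1OC(=O)/C=C/c1ccc(O)cc1 | intermediate
21 | (1S,3R,4R,5R)-1,3-dihydroxy-4,5-bis{[(2E)-3-(4-hydroxyphenyl)prop-2-enoyl]oxy}cyclohexane-1-carboxylic acid | O=C(/C=C/c1ccc(O)cc1)O[C@@H]1[C@H](O)C[C@@](O)(C(=O)O)C[C@H]1OC(=O)/C=C/c1ccc(O)cc1 | target

## Step count and least certain steps

Total: 15 steps. Longest linear sequence: 13 steps (steps 1–8 and 11–15); steps 9 and 10 form the side branch from 12.

**Step 8 (key step).** The coupling may show poor diastereofacial control, because only one carbonyl carries an α-alkoxy director and the required isomer has a syn-axial O1/O3 pair. The all-equatorial trans-diol or the cis-diol syn to O5 could compete. Simple reduction of the aldehydes, intermolecular coupling and reductive loss of the C5 alkoxy group are further escape paths. Fallback: set out from diene 9 and close the same bond as an alkene. Ring-closing metathesis with the second-generation Grubbs catalyst (CH2Cl2, 40 °C) should give tert-butyl (1S,5R)-5-[(4-methoxybenzyl)oxy]-1-[(triethylsilyl)oxy]cyclohex-3-ene-1-carboxylate F1. Dihydroxylation (OsO4 cat., N-methylmorpholine N-oxide, acetone/H2O) anti to the allylic ether oxygen would then install the cis 3,4-diol trans to O5 and rejoin the route at 11.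

**Step 5.** Facial discrimination may be insufficient, because the Lewis acid can also bind the 1,2-dicarbonyl unit in a five-membered chelate that carries no stereochemical information. Elimination of 4-methoxybenzyl alcohol from the β-alkoxy keto ester is a second hazard. Fallback with reagent control, setting out from 6:
- Wittig methylenation (Ph3P=CH2, THF, −78 → 0 °C) gives tert-butyl (4R)-4-[(4-methoxybenzyl)oxy]-2-methylidenehex-5-enoate F2.
- i-Bu2AlH reduction gives (4R)-4-[(4-methoxybenzyl)oxy]-2-methylidenehex-5-en-1-ol F3.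
- Sharpless asymmetric epoxidation gives {(2S)-2-[(2R)-2-[(4-methoxybenzyl)oxy]but-3-en-1-yl]oxiran-2-yl}methanol F4. Conditions are Ti(OiPr)4, natural L-(+)-diethyl tartrate (the enantiomer that turns 2-substituted allyl alcohols into (S)-2-substituted glycidols), t-BuOOH, 4 Å sieves, CH2Cl2, −20 °C. This sets C1 independently of C5.
- Vinylmagnesium bromide with catalytic CuI opens the epoxide at its CH2 terminus to give (2S,4R)-4-[(4-methoxybenzyl)oxy]-2-(prop-2-en-1-yl)hex-5-ene-1,2-diol F5.
- TEMPO/PhI(OAc)2 oxidation followed by Pinnick oxidation (NaClO2) gives (2S,4R)-2-hydroxy-4-[(4-methoxybenzyl)oxy]-2-(prop-2-en-1-yl)hex-5-enoic acid F6.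
- Esterification with N,N-dimethylformamide di-tert-butyl acetal rejoins the route at 8.

**Step 7.** Ozone may over-oxidise the electron-rich benzyl ether. The dialdehyde may also epimerise at the α-alkoxy carbon or lose the β-silyloxy group during ozonide reduction. Fallback from 9: twofold dihydroxylation (OsO4 cat., N-methylmorpholine N-oxide) gives tert-butyl 2-(2,3-dihydroxypropyl)-5,6-dihydroxy-4-[(4-methoxybenzyl)oxy]-2-[(triethylsilyl)oxy]hexanoate F7, with the two existing centres as in 9 and a mixture at the two new carbinols. Glycol cleavage with NaIO4 in buffered aqueous THF rejoins the route at 10.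

**Step 13.** The axial 3-OH may be acylated competitively, and base may promote acyl migration from O4 to the cis 3-OH. Fallback from 17:
- The 3-OH is capped (Et3SiOTf, 2,6-lutidine) to give tert-butyl 4-O-[(2E)-3-{4-[(tert-butyldimethylsilyl)oxy]phenyl}prop-2-enoyl]-5-O-(4-methoxybenzyl)-1,3-bis-O-(triethylsilyl)quinate F8.
- DDQ removal of the benzyl ether gives tert-butyl 4-O-[(2E)-3-{4-[(tert-butyldimethylsilyl)oxy]phenyl}prop-2-enoyl]-1,3-bis-O-(triethylsilyl)quinate F9.
- Acylation of the only free hydroxyl with 15 gives tert-butyl 4,5-bis-O-[(2E)-3-{4-[(tert-butyldimethylsilyl)oxy]phenyl}prop-2-enoyl]-1,3-bis-O-(triethylsilyl)quinate F10.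
- Buffered fluoride (Bu4NF/AcOH) removes all four silyl groups and rejoins the route at 20.

## Further compounds

F1 | step 8 | tert-butyl (1S,5R)-5-[(4-methoxybenzyl)oxy]-1-[(triethylsilyl)oxy]cyclohex-3-ene-1-carboxylate | C1=C[C@H](OCc2ccc(OC)cc2)C[C@](O[Si](CC)(CC)CC)(C(=O)OC(C)(C)C)C1
F2 | step 5 | tert-butyl (4R)-4-[(4-methoxybenzyl)oxy]-2-methylidenehex-5-enoate | C=C[C@H](OCc1ccc(OC)cc1)CC(=C)C(=O)OC(C)(C)C
F3 | step 5 | (4R)-4-[(4-methoxybenzyl)oxy]-2-methylidenehex-5-en-1-ol | C=C[C@H](OCc1ccc(OC)cc1)CC(=C)CO
F4 | step 5 | {(2S)-2-[(2R)-2-[(4-methoxybenzyl)oxy]but-3-en-1-yl]oxiran-2-yl}methanol | C=C[C@H](OCc1ccc(OC)cc1)C[C@]1(CO)CO1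
F5 | step 5 | (2S,4R)-4-[(4-methoxybenzyl)oxy]-2-(prop-2-en-1-yl)hex-5-ene-1,2-diol | C=C[C@H](OCc1ccc(OC)cc1)C[C@](O)(CO)CC=C
F6 | step 5 | (2S,4R)-2-hydroxy-4-[(4-methoxybenzyl)oxy]-2-(prop-2-en-1-yl)hex-5-enoic acid | C=C[C@H](OCc1ccc(OC)cc1)C[C@](O)(C(=O)O)CC=C
F7 | step 7 | tert-butyl 2-(2,3-dihydroxypropyl)-5,6-dihydroxy-4-[(4-methoxybenzyl)oxy]-2-[(triethylsilyl)oxy]hexanoate (existing centres as in 9) | OCC(O)[C@H](OCc1ccc(OC)cc1)C[C@](O[Si](CC)(CC)CC)(C(=O)OC(C)(C)C)CC(O)CO
F8 | step 13 | tert-butyl 4-O-[(2E)-3-{4-[(tert-butyldimethylsilyl)oxy]phenyl}prop-2-enoyl]-5-O-(4-methoxybenzyl)-1,3-bis-O-(triethylsilyl)quinate | O=C(/C=C/c1ccc(O[Si](C)(C)C(C)(C)C)cc1)O[C@@H]1[C@H](O[Si](CC)(CC)CC)C[C@@](O[Si](CC)(CC)CC)(C(=O)OC(C)(C)C)C[C@H]1OCc1ccc(OC)cc1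
F9 | step 13 | tert-butyl 4-O-[(2E)-3-{4-[(tert-butyldimethylsilyl)oxy]phenyl}prop-2-enoyl]-1,3-bis-O-(triethylsilyl)quinate | O=C(/C=C/c1ccc(O[Si](C)(C)C(C)(C)C)cc1)O[C@@H]1[C@H](O[Si](CC)(CC)CC)C[C@@](O[Si](CC)(CC)CC)(C(=O)OC(C)(C)C)C[C@H]1O
F10 | step 13 | tert-butyl 4,5-bis-O-[(2E)-3-{4-[(tert-butyldimethylsilyl)oxy]phenyl}prop-2-enoyl]-1,3-bis-O-(triethylsilyl)quinate | O=C(/C=C/c1ccc(O[Si](C)(C)C(C)(C)C)cc1)O[C@@H]1[C@H](O[Si](CC)(CC)CC)C[C@@](O[Si](CC)(CC)CC)(C(=O)OC(C)(C)C)C[C@H]1OC(=O)/C=C/c1ccc(O[Si](C)(C)C(C)(C)C)cc1
A1 | alternative 1 | 3-deoxy-D-arabino-heptulosonic acid 7-phosphate | OC(=O)C(=O)C[C@@H](O)[C@H](O)[C@H](O)COP(=O)(O)O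
A2 | alternative 1 | 3-dehydroquinic acid | O[C@@H]1C(=O)C[C@@](O)(C(=O)O)C[C@H]1O
A3 | alternative 1 | (−)-quinic acid | O[C@@H]1[C@H](O)C[C@@](O)(C(=O)O)C[C@H]1O
A4 | alternative 2 | 2-deoxy-D-ribose (open-chain form) | O=CC[C@H](O)[C@H](O)CO
A5 | alternative 2 | 2-deoxy-L-ribose (open-chain form) | O=CC[C@@H](O)[C@@H](O)CO
A6 | alternative 2 | (4R,5R)-2,2-dimethyl-5-(2-oxopropyl)-1,3-dioxolane-4-carbaldehyde | CC(=O)C[C@H]1OC(C)(C)O[C@H]1C=O
A7 | alternative 2 | (3R,4S,5R)-5-hydroxy-3,4-O-isopropylidene-3,4-dihydroxycyclohexanone | O=C1C[C@H]2OC(C)(C)O[C@H]2[C@H](O)C1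
A8 | alternative 3 | allyl 3-O-(tert-butyldimethylsilyl)-4,5-bis-O-(carboxyacetyl)quinate | OC(=O)CC(=O)O[C@@H]1[C@H](O[Si](C)(C)C(C)(C)C)C[C@@](O)(C(=O)OCC=C)C[C@H]1OC(=O)CC(=O)O
A9 | alternative 3 | 4-hydroxybenzaldehyde | O=Cc1ccc(O)cc1
A10 | alternative 3 | 3-O-(tert-butyldimethylsilyl) derivative of the target's allyl ester | O=C(/C=C/c1ccc(O)cc1)O[C@@H]1[C@H](O[Si](C)(C)C(C)(C)C)C[C@@](O)(C(=O)OCC=C)C[C@H]1OC(=O)/C=C/c1ccc(O)cc1
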